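The numbers in the tables come from a simulation on assumed constants; noise was put on by code.

**The question.** How much of the electrophile has reacted after 12 min in eta, beta and zeta, which differ in free base, and does that base change it?

| setting | maple | larch | eta | beta | zeta |
|---|---|---|---|---|---|
| electrophile | 2.0 × 10⁻⁴ M | 2.0 × 10⁻⁴ M | 2.0 × 10⁻⁴ M | 2.0 × 10⁻⁴ M | 2.0 × 10⁻⁴ M |
| nucleophile | 0.24 mM | 0.24 mM | 0.240 mM | 0.240 mM | 0.240 mM |
| free base | 0.35 mM | 1.8 mM | 0.300 mM | 1.20 mM | 0.600 mM |
| remark | run made earlier | run made earlier |  |  |  |
| time |  |  | 12 min | 12 min | 12 min |

| run | time / min | electrophile / % | target / % |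
|---|---|---|---|
| maple | 0.833 | 78 | 16 |
| maple | 1.50 | 75 | 31 |
| maple | 2.50 | 63 | 36 |
| maple | 3.00 | 58 | 42 |
| maple | 4.00 | 53 | 50 |
| maple | 5.00 | 45 | 51 |
| maple | 6.00 | 39 | 57 |
| larch | 0.333 | 90 | 12 |
| larch | 1.00 | 83 | 19 |
| larch | 1.50 | 71 | 28 |
| larch | 2.50 | 62 | 37 |
| larch | 4.00 | 52 | 49 |
| larch | 5.00 | 47 | 58 |
| larch | 6.00 | 38 | 59 |

(each reading ± 2 percentage points)

- part of the electrophile that has reacted at the end, eta
- part of the electrophile that has reacted at the end, beta
- part of the electrophile that has reacted at the end, zeta
- what raising the concentration of free base from its lowest to its highest value here does to the part of the electrophile that has reacted (changes below 5 percentage points count as none) (no change / it falls / it rises)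

- the earlier runs were read with a standard deviation of 2 percentage points
- reactions considered so far: electrophile + nucleophile <-> acid set free + target; acid set free + free base <-> salt of the base; nucleophile + acid set free <-> protonated nucleophile; nucleophile <-> dormant form

**The readings.** Between maple and larch, c(free base) differs by a factor of 5.14, yet at 6.00 min the electrophile reads 39% and 38%, with a scatter of 2 percentage points. The rate is therefore taken as k·c(electrophile)·c(nucleophile), with free base absent and the nucleophile counted as its charge minus what has reacted.

**Clock number.** The last maple reading gives k, and with it D = 2.32, the clock number: the asked time divided by the second-order lifetime, the reciprocal of k·c(electrophile). It carries the scatter of that reading. With ρ, the charge of nucleophile over that of electrophile, here 1.20, the electrophile is the limiting reagent. The part left is (ρ−1)/(ρ·exp(D(ρ−1))−1), which is 22.0%, so this reckoning gives 78.0% reacted.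

**Enough alone?** D assumes that free base takes up the acid set free. Eta has the lowest charge of free base, and even its 0.300 mM is more than the 2.0 × 10⁻⁴ M of electrophile that can release acid. The reckoning therefore gives eta, beta and zeta one figure.

**The forecast.** It gives 77%, 77% and 77%, with no change, lower than the reckoning here: “so the nucleophile should not be lost by protonation and no stall is expected”.

**The flasks.** Eta gives 75.8%, beta 76.1% and zeta 76.0%: no change, with a change of 0.28 points.

    electrophile + nucleophile ⇌ acid set free + target (K = 25.8, k = 85.2 M⁻¹ s⁻¹)
    acid set free + free base ⇌ salt of the base (K = 8.60 × 10⁶ M⁻¹, k = 1680 M⁻¹ s⁻¹)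
    nucleophile + acid set free ⇌ protonated nucleophile, settled at all times (K = 1.30 × 10⁵ M⁻¹)
    nucleophile ⇌ dormant form (K = 4.76, k = 0.296 s⁻¹)

**Acid and base.** In beta at 2.62 min, acid set free has a half-life of 0.37 s against free base, far shorter than the 4.9 min of the electrophile by its own step, each by the forward rate alone. At 12.0 min beta holds 5.20 × 10⁻⁸ M of acid set free beside 1.52 × 10⁻⁴ M of salt of the base.

**Second flask.** The neighbouring flask is beta with 9.6 × 10⁻⁵ M of nucleophile, so D stays 2.32 while ρ falls to 0.480, and the nucleophile becomes the limiting reagent. The same expression leaves 60.7%, so 39.3% has reacted; the computed neighbouring flask gives 38.0%.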